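Locants C1–C11 are those of the target (ring A = C1–C6, ring B = C6–C11) and are used for all intermediates.

## The problem

Target 24 is a spiro[5.5]undecane in which the spiro carbon C6 is bonded directly to the gem-dimethyl carbon C1, so two quaternary carbons are adjacent, and ring B holds a third fully substituted carbon, the tertiary chloride C9. Five stereocentres must be set: C2 (Br) and C3 (OH) on ring A as a trans-diequatorial bromohydrin, C6, and C8 (Br)/C9 (Cl, CH3) on ring B as a trans bromochloride with bromine cis to C1 and chlorine cis to C5. C6 is stereogenic only because the two arms of ring B differ, so the ring A and ring B centres are remote from each other and neither ring can be trusted to control the other. C6 can nevertheless relay to ring B, because the bulky C1 side sits equatorial on ring B and holds the C5 carbon axial over one face. That same bias makes the ring B pattern awkward: the halogens are diequatorial, whereas plain anti addition of BrCl to a C8=C9 alkene should open the bromonium ion diaxially and put bromine on the face of C5. The tertiary chloride and the secondary bromides ionise or eliminate easily, the bromohydrin closes to an epoxide with base, and the exocyclic methylene can move into ring A with acid, so organometallic steps must precede the halogens and the last steps must be mild. The enabling feature is that C8 can be a ketone: C6 is then the β-carbon of a cyclohexenone carrying the C5 carboxyl group, and the C6–C1 bond can be made by radical recombination in an enone–alkene photocycloaddition instead of by polar addition to a hindered centre.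

## Retrosynthesis

**24 from 23 (C3–C4 bond).** Ring A is opened between C3 and C4, which leads to aldehyde 23 with an isopropenyl group on C6. The forward reaction is a type 2 carbonyl-ene closure that forms the ring, the carbinol and the exocyclic methylene together. An aldol closure onto a C5 methyl ketone would need a later methylenation next to a base-sensitive bromohydrin. Brominating a ring A ketone would have to discriminate C2 from the more acidic C4. The ene step must place the C–O bond equatorial, trans to bromine.

**23 from 19 (C2–Br, C5=CH2, C3 oxidation level).** Because C6 cannot control ring A, C2 is set by reagent control: enamine-catalysed α-bromination of aldehyde 22, where C2 is the only α-position. Aldehyde 22 comes from alcohol 21 and silyl ether 20, and the isopropenyl group of 20 from methyl ketone 19. All of these are functional-group changes on a fixed skeleton.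

**19 from 16 (C9–Cl, C5–CH3).** The ring B halogen pattern is traced to bromolactone 16. Methyllithium turns the lactone carbonyl into the C5 methyl ketone (hydroxy ketone 18, through hemiketal 17). The tertiary C9–O bond is then exchanged for C9–Cl with retention, because the anti bromine on C8 bridges as the oxygen leaves. This is preferred to BrCl addition to a ring B alkene, which should give the diaxial isomer with the wrong face.

**16 from 15 (C8–Br, C9–O).** Bromolactonisation of acid 15 removes both ring B heteroatom centres. The axial carboxyl on C6 can reach C9 only from the face on which chlorine must end, and bromine must enter anti, on the face of C1. The precursor has only the C6 stereocentre.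

**15 from 11 (redox, auxiliary release).** Acid 15 comes from diester 11 by full reduction to diol 12, silylation of the unhindered alcohol (13) and oxidation of the neopentyl alcohol through aldehyde 14. The two esters of 11 cannot be told apart by a nucleophile, but the two alcohols of 12 differ greatly in hindrance.

**11 from 8 (C9–CH3, C8 deoxygenation).** The C8=C9 methyl alkene comes from ketone 8 by methylation at C9 (9), enol triflate formation (10) and reduction. The ketone is the only handle on ring B and is used once for the methyl group and once for the alkene position.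

**8 from 7 (C7–C2 reconnection).** Keto diester 8 is the formal conjugate adduct of an ester enolate equivalent to a β-substituted enone. Reconnecting C7 to C2 gives cyclobutane 7, whose strain and γ-keto ester arrangement allow reductive cleavage of exactly this bond.

**7 from 5 and 6 (C6–C1 and C7–C2).** The cyclobutane is cut into enone ester 5 and methyl 3-methylbut-2-enoate 6. This is the only cut in the route that makes the quaternary–quaternary bond, and it does so from two simple achiral π-systems plus a recoverable auxiliary. The forward reaction must be head-to-head and must select one enone face.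

**5 from 3 and 4; 3 from 1.** Ester 5 is made from acid 3 and (1R,2S,5R)-8-phenylmenthol 4, and 3 from 3-methoxybenzoic acid 1 by Birch reduction through the dihydro acid 2.

## Roads not taken

Alternative 1: The C6–C11 bond is cut. KOt-Bu would convert phenol tosylate A3, made from 3,5-dimethylphenol A2, into its phenoxide, whose para carbon displaces the tosylate to give spirotrienone A1. The start is cheap, the spiro carbon is made by a robust intramolecular C-alkylation, the ring B methyl alkene is already in place, and the skeleton is reached in fewer steps and without photochemistry. Against that, A1 is achiral, and the para carbon is flanked by two methyl groups, so O-alkylation may compete. One of two enantiotopic enone arms must then accept a methyl group at a β-carbon next to the spiro centre, which is the same quaternary–quaternary problem recast as an enantioselective conjugate addition. The other arm must be deconjugated to the exocyclic alkene and given C2–Br and C3–OH. The chosen plan is longer to the skeleton but arrives with C6 defined and the gem-dimethyl carbon attached.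

Alternative 2: The C10–C11 and C6–C1 bonds are cut. AgSbF6 would ionise the cis-allylic chloride of cyclopentanol A5, the 1,1-disubstituted alkene would close ring B on the allyl cation, and migration of the gem-dimethyl carbon would expand the ring to ketone A4. This is the most economical skeleton-building step of the three, and it could in principle relay the ring A centres to C6 through a stereospecific shift. The weak points are as follows:
- A5 carries a secondary bromide next to the migrating carbon under strongly ionising conditions, so bromine participation and elimination are likely.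
- The allyl cation can react at either terminus and can lose its geometry.
- The facial course of the alkene attack, which fixes C6, is unproven.
- A5 is itself a demanding target, with three contiguous stereocentres on a cyclopentane.
- A4 then meets the ring B bromochlorination problem with a C5 ketone that cannot deliver a nucleophile to C9.

The chosen plan is longer, but each step has close precedent, and it keeps the C5 carboxyl group for the halogenation.

Key step: step 3

## Route

Assumption 1: the open face of enone 5 is taken from the π-stacking model of 8-phenylmenthyl enoates and is assumed to give the C6 configuration drawn in 7; if the sense is opposite, the enantiomeric auxiliary is used and nothing else changes.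

Assumption 2: (2R,5R)-2,5-diphenylpyrrolidine is assumed to be the catalyst enantiomer that gives the 2S bromide 23; if not, its antipode is used.

Step 1
Reactants: 1 3-methoxybenzoic acid
Product: 3 3-oxocyclohex-1-ene-1-carboxylic acid, via dihydroanisic acid 2 (not isolated)
Conditions: Na, NH3 (l), EtOH, −78 °C; then 2 M HCl, 60 °C
Reagents that add atoms: water (O)
Why: Birch reduction of the benzoate gives the 1,4-dihydro acid 2; aqueous acid hydrolyses the enol ether and moves the remaining double bond into conjugation with both carbonyl groups, the thermodynamic isomer.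

Step 2
Reactants: 3 3-oxocyclohex-1-ene-1-carboxylic acid; 4 (1R,2S,5R)-8-phenylmenthol
Product: 5 (1R,2S,5R)-8-phenylmenthyl 3-oxocyclohex-1-ene-1-carboxylate
Conditions: DCC, DMAP (cat.), CH2Cl2, 0 °C to rt
Reagents that add atoms: none
Why: Steglich esterification; carbodiimide activation and acyl transfer by DMAP couple the hindered secondary alcohol without touching the enone.

Step 3
Reactants: 5 (1R,2S,5R)-8-phenylmenthyl 3-oxocyclohex-1-ene-1-carboxylate; 6 methyl 3-methylbut-2-enoate
Product: 7 8-methyl 6-[(1R,2S,5R)-8-phenylmenthyl] (1S,6R,8S)-7,7-dimethyl-2-oxobicyclo[4.2.0]octane-6,8-dicarboxylate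
Conditions: hν (350 nm, Pyrex), 6 (10 equiv), CH2Cl2, −40 °C
Reagents that add atoms: none
Why: Enone–alkene [2+2] photocycloaddition: excitation of 5 and intersystem crossing give the triplet enone, which adds to 6 stepwise through a triplet 1,4-diradical that closes after spin inversion. The cyclobutane is therefore closed by radical recombination and not by a polar ring closure, which is why the bond between the fully substituted carbons C6 and C1 can form. The step needs head-to-head regiochemistry (ester-bearing carbon on the enone α-carbon, dimethyl carbon on the β-carbon); donor-substituted alkene carbons bond to the enone β-carbon and acceptor-substituted ones to the α-carbon, and either first bond leaves a tertiary or ester-stabilised radical. C6 is controlled by the auxiliary: the phenyl ring stacks over one face of the enoate, the alkene enters from the open face, and low temperature favours the stacked conformer. The ring-fusion centre (C7) is controlled by strain, since the cis-fused bicyclo[4.2.0]octanone is favoured and any trans-fused adduct epimerises on alumina. The ester-bearing centre (C2) is not controlled and is drawn as one epimer. Neither of these two centres matters, because both become CH2 in step 4. The closest known reaction type is the photocycloaddition of 3-alkoxycarbonylcyclohexenones, including chiral esters, to alkenes.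

Step 4
Reactants: 7 8-methyl 6-[(1R,2S,5R)-8-phenylmenthyl] (1S,6R,8S)-7,7-dimethyl-2-oxobicyclo[4.2.0]octane-6,8-dicarboxylate
Product: 8 (1R,2S,5R)-8-phenylmenthyl (1R)-1-(4-methoxy-2-methyl-4-oxobutan-2-yl)-3-oxocyclohexane-1-carboxylate
Conditions: SmI2 (2.5 equiv), THF/MeOH, −78 °C
Reagents that add atoms: none
Why: Ketyl fragmentation of a cyclobutyl ketone: electron transfer from divalent samarium to the ketone and β-scission of the exocyclic cyclobutane bond, which is aligned with the ketyl and leaves an ester-stabilised radical; a second electron and protonation give the keto diester. All ring-fusion and C2 epimers of 7 converge on 8.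

Step 5
Reactants: 8 (1R,2S,5R)-8-phenylmenthyl (1R)-1-(4-methoxy-2-methyl-4-oxobutan-2-yl)-3-oxocyclohexane-1-carboxylate
Product: 9 (1R,2S,5R)-8-phenylmenthyl (1R,4RS)-1-(4-methoxy-2-methyl-4-oxobutan-2-yl)-4-methyl-3-oxocyclohexane-1-carboxylate
Conditions: LiN(iPr)2 (LDA), THF, −78 °C; then MeI, −78 to −20 °C
Reagents that add atoms: iodomethane (CI)
Why: Kinetic enolate alkylation; the amide base removes a proton from the ketone α-CH2 remote from the quaternary carbon, leaving the neopentyl α-position and the less acidic ester. The new centre need not be controlled because it becomes sp2 in step 6.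

Step 6
Reactants: 9 (1R,2S,5R)-8-phenylmenthyl (1R,4RS)-1-(4-methoxy-2-methyl-4-oxobutan-2-yl)-4-methyl-3-oxocyclohexane-1-carboxylate
Product: 10 (1R,2S,5R)-8-phenylmenthyl (1R)-1-(4-methoxy-2-methyl-4-oxobutan-2-yl)-4-methyl-3-(trifluoromethanesulfonyloxy)cyclohex-3-ene-1-carboxylate
Conditions: Tf2O, 2,6-di-tert-butyl-4-methylpyridine, CH2Cl2, 0 °C to rt
Reagents that add atoms: trifluoromethanesulfonic anhydride (O=S(=O)(OS(=O)(=O)C(F)(F)F)C(F)(F)F)
Why: Enol triflate formation under equilibrating conditions; O-triflation and proton loss favour the more substituted C8=C9 enol triflate, and both C9 epimers converge.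

Step 7
Reactants: 10 (1R,2S,5R)-8-phenylmenthyl (1R)-1-(4-methoxy-2-methyl-4-oxobutan-2-yl)-4-methyl-3-(trifluoromethanesulfonyloxy)cyclohex-3-ene-1-carboxylate
Product: 11 (1R,2S,5R)-8-phenylmenthyl (1R)-1-(4-methoxy-2-methyl-4-oxobutan-2-yl)-4-methylcyclohex-3-ene-1-carboxylate
Conditions: Pd(OAc)2 (cat.), PPh3, HCO2H, Bu3N, DMF, 60 °C
Reagents that add atoms: none
Why: Palladium-catalysed formate reduction of an enol triflate: oxidative addition to zerovalent palladium, formate exchange, decarboxylation and C–H reductive elimination, with the alkene position retained and the esters untouched.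

Step 8
Reactants: 11 (1R,2S,5R)-8-phenylmenthyl (1R)-1-(4-methoxy-2-methyl-4-oxobutan-2-yl)-4-methylcyclohex-3-ene-1-carboxylate
Product: 12 3-[(1R)-1-(hydroxymethyl)-4-methylcyclohex-3-en-1-yl]-3-methylbutan-1-ol
Conditions: LiAlH4, THF, 0 °C to reflux
Reagents that add atoms: none
Why: Hydride reduction of both esters; the small AlH4− reaches the neopentyl ester that larger nucleophiles would not, the trisubstituted alkene is inert, and the auxiliary alcohol 4 is recovered.

Step 9
Reactants: 12 3-[(1R)-1-(hydroxymethyl)-4-methylcyclohex-3-en-1-yl]-3-methylbutan-1-ol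
Product: 13 [(1R)-4-methyl-1-{2-methyl-4-[tri(propan-2-yl)silyloxy]butan-2-yl}cyclohex-3-en-1-yl]methanol
Conditions: iPr3SiCl, imidazole, DMF, 0 °C
Reagents that add atoms: chlorotri(propan-2-yl)silane (CC(C)[Si](Cl)(C(C)C)C(C)C)
Why: Selective silylation; the bulky silyl chloride reacts with the unhindered primary alcohol, while the CH2OH between two quaternary carbons is far slower.

Step 10
Reactants: 13 [(1R)-4-methyl-1-{2-methyl-4-[tri(propan-2-yl)silyloxy]butan-2-yl}cyclohex-3-en-1-yl]methanol
Product: 15 (1R)-4-methyl-1-{2-methyl-4-[tri(propan-2-yl)silyloxy]butan-2-yl}cyclohex-3-ene-1-carboxylic acid, via carbaldehyde 14 (not isolated)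
Conditions: Dess–Martin periodinane, CH2Cl2, rt; then NaClO2, NaH2PO4, 2-methyl-2-butene, t-BuOH/H2O, 0 °C to rt
Reagents that add atoms: sodium chlorite ([Na+].[O-]Cl=O)
Why: Dess–Martin oxidation followed by Pinnick oxidation; neither needs an unhindered carbinol, and the alkene scavenger removes HOCl so that the ring alkene and the silyl ether survive.

Step 11
Reactants: 15 (1R)-4-methyl-1-{2-methyl-4-[tri(propan-2-yl)silyloxy]butan-2-yl}cyclohex-3-ene-1-carboxylic acid
Product: 16 (1S,4R,6S)-6-bromo-1-methyl-4-{2-methyl-4-[tri(propan-2-yl)silyloxy]butan-2-yl}-2-oxabicyclo[2.2.2]octan-3-one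
Conditions: NBS, MeCN, 0 °C, dark
Reagents that add atoms: N-bromosuccinimide (O=C1CCC(=O)N1Br)
Why: Bromolactonisation; the axial carboxyl group opens the bromonium ion at the tertiary carbon C9 (Markovnikov) through a boat, the mode by which hydroxyalkyl-substituted methylcyclohexenes close to cineole-type ethers. The tether fixes the C9–O bond cis to C5, and anti opening fixes bromine on C8 on the opposite face, cis to C1.

Step 12
Reactants: 16 (1S,4R,6S)-6-bromo-1-methyl-4-{2-methyl-4-[tri(propan-2-yl)silyloxy]butan-2-yl}-2-oxabicyclo[2.2.2]octan-3-one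
Product: 18 1-[(1R,3S,4S)-3-bromo-4-hydroxy-4-methyl-1-{2-methyl-4-[tri(propan-2-yl)silyloxy]butan-2-yl}cyclohexyl]ethan-1-one, via bicyclic hemiketal 17 (not isolated)
Conditions: MeLi (1.2 equiv), THF, −78 °C; then H2O
Reagents that add atoms: methyllithium ([Li]C)
Why: Single addition of an organolithium to a lactone; the tetrahedral lithium alkoxide persists at −78 °C and opens through hemiketal 17 only on work-up, so no free tertiary alkoxide is present to displace the neighbouring bromide. The carbonyl has no α-hydrogen, and the bridged bromide has no anti-periplanar hydrogen for E2.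

Step 13
Reactants: 18 1-[(1R,3S,4S)-3-bromo-4-hydroxy-4-methyl-1-{2-methyl-4-[tri(propan-2-yl)silyloxy]butan-2-yl}cyclohexyl]ethan-1-one
Product: 19 1-[(1R,3S,4S)-3-bromo-4-chloro-4-methyl-1-{2-methyl-4-[tri(propan-2-yl)silyloxy]butan-2-yl}cyclohexyl]ethan-1-one
Conditions: HCl (4 M in dioxane), CH2Cl2, −20 to 0 °C
Reagents that add atoms: hydrogen chloride (Cl)
Why: Tertiary alcohol to tertiary chloride with neighbouring-group participation by bromine; acid recloses 18 to hemiketal 17, whose C9–O bond is anti-periplanar to C8–Br and ionises through the bridged oxocarbenium ion to a bromonium ion. Chloride opens this ion at the tertiary carbon from the face the oxygen left (double inversion, net retention). The product relaxes to the chair with both halogens equatorial, where it no longer re-ionises.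

Step 14
Reactants: 19 1-[(1R,3S,4S)-3-bromo-4-chloro-4-methyl-1-{2-methyl-4-[tri(propan-2-yl)silyloxy]butan-2-yl}cyclohexyl]ethan-1-one
Product: 20 {3-[(1S,3S,4S)-3-bromo-4-chloro-4-methyl-1-(prop-1-en-2-yl)cyclohexyl]-3-methylbutoxy}tri(propan-2-yl)silane
Conditions: Cp2Ti(CH2)(Cl)AlMe2 (Tebbe reagent), pyridine, THF/toluene, −40 to 0 °C
Reagents that add atoms: Tebbe reagent Cp2TiCH2ClAlMe2 (C[Al-]1(C)C[Ti]([Cl+]1)(C1C=CC=C1)C1C=CC=C1)
Why: Titanium methylidene olefination ([2+2] addition and cycloreversion) of a hindered methyl ketone; pyridine releases Cp2Ti=CH2 and ties up Me2AlCl, so the tertiary chloride is not ionised. The reagent is non-basic, so the equatorial bromide and chloride are not eliminated.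

Step 15
Reactants: 20 {3-[(1S,3S,4S)-3-bromo-4-chloro-4-methyl-1-(prop-1-en-2-yl)cyclohexyl]-3-methylbutoxy}tri(propan-2-yl)silane
Product: 21 3-[(1S,3S,4S)-3-bromo-4-chloro-4-methyl-1-(prop-1-en-2-yl)cyclohexyl]-3-methylbutan-1-ol
Conditions: HF·pyridine, pyridine, THF, 0 °C
Reagents that add atoms: none
Why: Fluoride cleavage of a primary silyl ether under buffered, non-basic conditions that leave the alkyl halides and the 1,1-disubstituted alkene alone.

Step 16
Reactants: 21 3-[(1S,3S,4S)-3-bromo-4-chloro-4-methyl-1-(prop-1-en-2-yl)cyclohexyl]-3-methylbutan-1-ol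
Product: 22 3-[(1S,3S,4S)-3-bromo-4-chloro-4-methyl-1-(prop-1-en-2-yl)cyclohexyl]-3-methylbutanal
Conditions: Dess–Martin periodinane, CH2Cl2, 0 °C to rt
Reagents that add atoms: none
Why: Dess–Martin oxidation of an unhindered primary alcohol to the aldehyde under neutral conditions.

Step 17
Reactants: 22 3-[(1S,3S,4S)-3-bromo-4-chloro-4-methyl-1-(prop-1-en-2-yl)cyclohexyl]-3-methylbutanal
Product: 23 (2S)-2-bromo-3-[(1S,3S,4S)-3-bromo-4-chloro-4-methyl-1-(prop-1-en-2-yl)cyclohexyl]-3-methylbutanal
Conditions: (2R,5R)-2,5-diphenylpyrrolidine (20 mol%), PhCO2H (20 mol%), 4,4-dibromo-2,6-di-tert-butylcyclohexa-2,5-dien-1-one, CH2Cl2/pentane, −40 °C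
Reagents that add atoms: 4,4-dibromo-2,6-di-tert-butylcyclohexa-2,5-dien-1-one (CC(C)(C)C1=CC(Br)(Br)C=C(C(C)(C)C)C1=O)
Why: Enamine-catalysed α-bromination of an aldehyde; the chiral amine shields one enamine face and sets C2 independently of C6, and the mild bromine donor does not attack the isopropenyl group. The adjacent quaternary carbon slows enolisation of the product, which is used without chromatography.

Step 18
Reactants: 23 (2S)-2-bromo-3-[(1S,3S,4S)-3-bromo-4-chloro-4-methyl-1-(prop-1-en-2-yl)cyclohexyl]-3-methylbutanal
Product: 24 (2S,3S,6S,8S,9S)-2,8-dibromo-9-chloro-1,1,9-trimethyl-5-methylidenespiro[5.5]undecan-3-ol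
Conditions: MeAl(OC6H2-4-Br-2,6-tBu2)2 (MABR, 2 equiv), CH2Cl2, −78 to −40 °C
Reagents that add atoms: none
Why: Type 2 intramolecular carbonyl-ene reaction; the terminal carbon of the isopropenyl group attacks the aluminium-bound aldehyde in a chair, and an allylic methyl hydrogen is lost to give the exocyclic methylene. Bromine sits equatorial, anti to the forming bond, and the bulky aryloxide ligands together with the syn-axial methyl on C1 force the C–O bond equatorial, which gives the trans-diequatorial 3S carbinol. The oxygen-selective Lewis acid leaves the tertiary chloride alone.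

## Compound list

1 | 3-methoxybenzoic acid | COc1cccc(c1)C(=O)O | starting material
2 | 3-methoxycyclohexa-2,5-diene-1-carboxylic acid | COC1=CC(C(=O)O)C=CC1 | intermediate (not isolated)
3 | 3-oxocyclohex-1-ene-1-carboxylic acid | O=C1C=C(C(=O)O)CCC1 | intermediate
4 | (1R,2S,5R)-5-methyl-2-(2-phenylpropan-2-yl)cyclohexan-1-ol (8-phenylmenthol) | C[C@@H]1CC[C@H]([C@@H](C1)O)C(C)(C)c1ccccc1 | starting material
5 | (1R,2S,5R)-8-phenylmenthyl 3-oxocyclohex-1-ene-1-carboxylate | O=C1C=C(C(=O)O[C@@H]2C[C@H](C)CC[C@H]2C(C)(C)c2ccccc2)CCC1 | intermediate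
6 | methyl 3-methylbut-2-enoate | COC(=O)C=C(C)C | starting material
7 | 8-methyl 6-[(1R,2S,5R)-8-phenylmenthyl] (1S,6R,8S)-7,7-dimethyl-2-oxobicyclo[4.2.0]octane-6,8-dicarboxylate (cis-fused; C8 epimer drawn) | O=C1CCC[C@@]2(C(=O)O[C@@H]3C[C@H](C)CC[C@H]3C(C)(C)c3ccccc3)[C@@H]1[C@H](C(=O)OC)C2(C)C | intermediate
8 | (1R,2S,5R)-8-phenylmenthyl (1R)-1-(4-methoxy-2-methyl-4-oxobutan-2-yl)-3-oxocyclohexane-1-carboxylate | O=C1CCC[C@](C(=O)O[C@@H]2C[C@H](C)CC[C@H]2C(C)(C)c2ccccc2)(C(C)(C)CC(=O)OC)C1 | intermediate
9 | (1R,2S,5R)-8-phenylmenthyl (1R,4RS)-1-(4-methoxy-2-methyl-4-oxobutan-2-yl)-4-methyl-3-oxocyclohexane-1-carboxylate (C4 epimers) | O=C1C(C)CC[C@](C(=O)O[C@@H]2C[C@H](C)CC[C@H]2C(C)(C)c2ccccc2)(C(C)(C)CC(=O)OC)C1 | intermediate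
10 | (1R,2S,5R)-8-phenylmenthyl (1R)-1-(4-methoxy-2-methyl-4-oxobutan-2-yl)-4-methyl-3-(trifluoromethanesulfonyloxy)cyclohex-3-ene-1-carboxylate | CC1=C(OS(=O)(=O)C(F)(F)F)C[C@@](C(=O)O[C@@H]2C[C@H](C)CC[C@H]2C(C)(C)c2ccccc2)(C(C)(C)CC(=O)OC)CC1 | intermediate
11 | (1R,2S,5R)-8-phenylmenthyl (1R)-1-(4-methoxy-2-methyl-4-oxobutan-2-yl)-4-methylcyclohex-3-ene-1-carboxylate | CC1=CC[C@@](C(=O)O[C@@H]2C[C@H](C)CC[C@H]2C(C)(C)c2ccccc2)(C(C)(C)CC(=O)OC)CC1 | intermediate
12 | 3-[(1R)-1-(hydroxymethyl)-4-methylcyclohex-3-en-1-yl]-3-methylbutan-1-ol | CC1=CC[C@@](CO)(C(C)(C)CCO)CC1 | intermediate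
13 | [(1R)-4-methyl-1-{2-methyl-4-[tri(propan-2-yl)silyloxy]butan-2-yl}cyclohex-3-en-1-yl]methanol | CC1=CC[C@@](CO)(C(C)(C)CCO[Si](C(C)C)(C(C)C)C(C)C)CC1 | intermediate
14 | (1R)-4-methyl-1-{2-methyl-4-[tri(propan-2-yl)silyloxy]butan-2-yl}cyclohex-3-ene-1-carbaldehyde | CC1=CC[C@@](C=O)(C(C)(C)CCO[Si](C(C)C)(C(C)C)C(C)C)CC1 | intermediate (not isolated)
15 | (1R)-4-methyl-1-{2-methyl-4-[tri(propan-2-yl)silyloxy]butan-2-yl}cyclohex-3-ene-1-carboxylic acid | CC1=CC[C@@](C(=O)O)(C(C)(C)CCO[Si](C(C)C)(C(C)C)C(C)C)CC1 | intermediate
16 | (1S,4R,6S)-6-bromo-1-methyl-4-{2-methyl-4-[tri(propan-2-yl)silyloxy]butan-2-yl}-2-oxabicyclo[2.2.2]octan-3-one | O=C1O[C@@]2(C)CC[C@]1(C(C)(C)CCO[Si](C(C)C)(C(C)C)C(C)C)C[C@@H]2Br | intermediate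
17 | (1S,4R,6S)-6-bromo-1,3-dimethyl-4-{2-methyl-4-[tri(propan-2-yl)silyloxy]butan-2-yl}-2-oxabicyclo[2.2.2]octan-3-ol (C3 epimers) | CC1(O)O[C@@]2(C)CC[C@]1(C(C)(C)CCO[Si](C(C)C)(C(C)C)C(C)C)C[C@@H]2Br | intermediate (not isolated)
18 | 1-[(1R,3S,4S)-3-bromo-4-hydroxy-4-methyl-1-{2-methyl-4-[tri(propan-2-yl)silyloxy]butan-2-yl}cyclohexyl]ethan-1-one | C[C@]1(O)CC[C@](C(C)=O)(C(C)(C)CCO[Si](C(C)C)(C(C)C)C(C)C)C[C@@H]1Br | intermediate
19 | 1-[(1R,3S,4S)-3-bromo-4-chloro-4-methyl-1-{2-methyl-4-[tri(propan-2-yl)silyloxy]butan-2-yl}cyclohexyl]ethan-1-one | C[C@]1(Cl)CC[C@](C(C)=O)(C(C)(C)CCO[Si](C(C)C)(C(C)C)C(C)C)C[C@@H]1Br | intermediate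
20 | {3-[(1S,3S,4S)-3-bromo-4-chloro-4-methyl-1-(prop-1-en-2-yl)cyclohexyl]-3-methylbutoxy}tri(propan-2-yl)silane | C[C@]1(Cl)CC[C@](C(C)=C)(C(C)(C)CCO[Si](C(C)C)(C(C)C)C(C)C)C[C@@H]1Br | intermediate
21 | 3-[(1S,3S,4S)-3-bromo-4-chloro-4-methyl-1-(prop-1-en-2-yl)cyclohexyl]-3-methylbutan-1-ol | C[C@]1(Cl)CC[C@](C(C)=C)(C(C)(C)CCO)C[C@@H]1Br | intermediate
22 | 3-[(1S,3S,4S)-3-bromo-4-chloro-4-methyl-1-(prop-1-en-2-yl)cyclohexyl]-3-methylbutanal | C[C@]1(Cl)CC[C@](C(C)=C)(C(C)(C)CC=O)C[C@@H]1Br | intermediate
23 | (2S)-2-bromo-3-[(1S,3S,4S)-3-bromo-4-chloro-4-methyl-1-(prop-1-en-2-yl)cyclohexyl]-3-methylbutanal | C[C@]1(Cl)CC[C@](C(C)=C)(C(C)(C)[C@H](Br)C=O)C[C@@H]1Br | intermediate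
24 | (2S,3S,6S,8S,9S)-2,8-dibromo-9-chloro-1,1,9-trimethyl-5-methylidenespiro[5.5]undecan-3-ol | C=C1C[C@H](O)[C@@H](Br)C(C)(C)[C@]12CC[C@](C)(Cl)[C@@H](Br)C2 | target

## Step count and risk

Total step count: 18. Longest linear sequence: 18 steps, from 1 to 24; 4 and 6 enter as purchased reagents.

**Step 3 (key step).** The most likely failures are bonding in the head-to-tail sense, or slow addition with hydrogen abstraction from the alkene methyl groups, because the alkene is both electron-poor and trisubstituted. Facial selection may also be eroded by rotation about the enoate C–C bond. The fallback sets out from 5 and makes the same C6–C1 bond thermally. TiCl4-promoted Hosomi–Sakurai conjugate addition of trimethyl(3-methylbut-2-en-1-yl)silane, which reacts at its dimethyl-substituted γ-carbon, would give the 1,1-dimethylallyl keto ester F1 under the same auxiliary control. Methylation, triflation and formate reduction as in steps 5 to 7 would lead through the methyl ketone F2 and the enol triflate F3 to the diene ester F4. LiAlH4 would give the neopentyl alcohol F5, and hydroboration of the monosubstituted vinyl group with 9-BBN, then NaOH/H2O2, would give diol 12, where the route is rejoined.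

**Step 6.** Enolisation toward C7 instead of C9 would give the regioisomeric enol triflate, because the thermodynamic preference for the more substituted enol is only moderate. The fallback sets out from 8 and makes the enolate regiospecifically. Kinetic enolate formation and trapping with Eschenmoser's salt would give the Mannich base F6, and quaternisation with MeI followed by NaHCO3 would give the α-methylene ketone F7. Conjugate reduction with LiBH(sBu)3 at −78 °C would generate only the C8–C9 enolate, and PhNTf2 would trap it as 10.

**Step 11.** The carboxylate may close onto C8 instead of C9, giving a five-membered lactone through a chair-like, anti-Markovnikov opening, or the bromonium ion on the other face may be captured by an external nucleophile. The fallback sets out from 13 and uses the alcohol as the internal nucleophile, for which closure at the tertiary carbon has the closest precedent. NBS would give the bicyclic bromo ether F8, and RuCl3 (cat.)/NaIO4 would oxidise its ring O–CH2 group, the only dialkyl ether carbon that bears hydrogen, to lactone 16; the carbon next to the bulky silyloxy group is expected to react far more slowly.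

**Step 13.** The open-chain form of 18, in which C–O and C–Br are gauche, may ionise without bromine bridging. Chloride would then be captured from the axial face, or a proton lost, and the C9 configuration would be eroded. The fallback sets out from 16, where the bicycle holds C9–O anti-periplanar to C8–Br. TiCl4 in CH2Cl2 would cleave the tertiary alkyl–oxygen bond with chloride return to give the chloro acid F9. Oxalyl chloride would give the acid chloride F10, and Me2CuLi at −78 °C would give ketone 19.

**Step 18.** The aluminium-bound oxygen may take the axial position, as the polar Felkin–Anh arrangement and a closed ene transition state would prefer, which gives the C3 epimer. The Lewis acid may also ionise the tertiary chloride. The fallback sets out from 23 and sets C3 by substitution instead. Me2AlCl, which favours the closed transition state, would deliberately give the axial alcohol F11. Mitsunobu reaction with 4-nitrobenzoic acid would invert C3 to give the ester F12, and K2CO3/MeOH at 0 °C would release 24.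

## Further compounds

F1 | step 3 | (1R,2S,5R)-8-phenylmenthyl (1R)-1-(2-methylbut-3-en-2-yl)-3-oxocyclohexane-1-carboxylate | O=C1CCC[C@](C(=O)O[C@@H]2C[C@H](C)CC[C@H]2C(C)(C)c2ccccc2)(C(C)(C)C=C)C1
F2 | step 3 | (1R,2S,5R)-8-phenylmenthyl (1R,4RS)-4-methyl-1-(2-methylbut-3-en-2-yl)-3-oxocyclohexane-1-carboxylate | O=C1C(C)CC[C@](C(=O)O[C@@H]2C[C@H](C)CC[C@H]2C(C)(C)c2ccccc2)(C(C)(C)C=C)C1
F3 | step 3 | (1R,2S,5R)-8-phenylmenthyl (1R)-4-methyl-1-(2-methylbut-3-en-2-yl)-3-(trifluoromethanesulfonyloxy)cyclohex-3-ene-1-carboxylate | CC1=C(OS(=O)(=O)C(F)(F)F)C[C@@](C(=O)O[C@@H]2C[C@H](C)CC[C@H]2C(C)(C)c2ccccc2)(C(C)(C)C=C)CC1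
F4 | step 3 | (1R,2S,5R)-8-phenylmenthyl (1R)-4-methyl-1-(2-methylbut-3-en-2-yl)cyclohex-3-ene-1-carboxylate | CC1=CC[C@@](C(=O)O[C@@H]2C[C@H](C)CC[C@H]2C(C)(C)c2ccccc2)(C(C)(C)C=C)CC1
F5 | step 3 | [(1R)-4-methyl-1-(2-methylbut-3-en-2-yl)cyclohex-3-en-1-yl]methanol | CC1=CC[C@@](CO)(C(C)(C)C=C)CC1
F6 | step 6 | (1R,2S,5R)-8-phenylmenthyl (1R,4RS)-4-[(dimethylamino)methyl]-1-(4-methoxy-2-methyl-4-oxobutan-2-yl)-3-oxocyclohexane-1-carboxylate | O=C1C(CN(C)C)CC[C@](C(=O)O[C@@H]2C[C@H](C)CC[C@H]2C(C)(C)c2ccccc2)(C(C)(C)CC(=O)OC)C1
F7 | step 6 | (1R,2S,5R)-8-phenylmenthyl (1R)-1-(4-methoxy-2-methyl-4-oxobutan-2-yl)-4-methylidene-3-oxocyclohexane-1-carboxylate | O=C1C(=C)CC[C@](C(=O)O[C@@H]2C[C@H](C)CC[C@H]2C(C)(C)c2ccccc2)(C(C)(C)CC(=O)OC)C1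
F8 | step 11 | (1S,4R,6S)-6-bromo-1-methyl-4-{2-methyl-4-[tri(propan-2-yl)silyloxy]butan-2-yl}-2-oxabicyclo[2.2.2]octane | C1O[C@@]2(C)CC[C@]1(C(C)(C)CCO[Si](C(C)C)(C(C)C)C(C)C)C[C@@H]2Br
F9 | step 13 | (1R,3S,4S)-3-bromo-4-chloro-4-methyl-1-{2-methyl-4-[tri(propan-2-yl)silyloxy]butan-2-yl}cyclohexane-1-carboxylic acid | C[C@]1(Cl)CC[C@](C(=O)O)(C(C)(C)CCO[Si](C(C)C)(C(C)C)C(C)C)C[C@@H]1Br
F10 | step 13 | (1R,3S,4S)-3-bromo-4-chloro-4-methyl-1-{2-methyl-4-[tri(propan-2-yl)silyloxy]butan-2-yl}cyclohexane-1-carbonyl chloride | C[C@]1(Cl)CC[C@](C(=O)Cl)(C(C)(C)CCO[Si](C(C)C)(C(C)C)C(C)C)C[C@@H]1Br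
F11 | step 18 | (2S,3R,6S,8S,9S)-2,8-dibromo-9-chloro-1,1,9-trimethyl-5-methylidenespiro[5.5]undecan-3-ol | C=C1C[C@@H](O)[C@@H](Br)C(C)(C)[C@]12CC[C@](C)(Cl)[C@@H](Br)C2
F12 | step 18 | (2S,3S,6S,8S,9S)-2,8-dibromo-9-chloro-1,1,9-trimethyl-5-methylidenespiro[5.5]undecan-3-yl 4-nitrobenzoate | C=C1C[C@H](OC(=O)c3ccc(cc3)[N+](=O)[O-])[C@@H](Br)C(C)(C)[C@]12CC[C@](C)(Cl)[C@@H](Br)C2
A1 | alternative 1 | 1,5,9-trimethylspiro[5.5]undeca-1,4,8-trien-3-one | CC1=CC(=O)C=C(C)C12CCC(C)=CC2
A2 | alternative 1 | 3,5-dimethylphenol | Cc1cc(O)cc(C)c1
A3 | alternative 1 | (Z)-5-(4-hydroxy-2,6-dimethylphenyl)-3-methylpent-3-en-1-yl 4-methylbenzenesulfonate | Cc1cc(O)cc(C)c1C/C=C(C)\CCOS(=O)(=O)c1ccc(C)cc1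
A4 | alternative 2 | spiro[5.5]undecenone with ring A ketone, silyl ether and bromide and the ring B trisubstituted alkene | O=C1C[C@H](O[Si](C)(C)C(C)(C)C)[C@@H](Br)C(C)(C)[C@]12CCC(C)=CC2
A5 | alternative 2 | (3S,4S)-3-bromo-4-(tert-butyldimethylsilyloxy)-1-[(Z)-6-chloro-5-methylhexa-1,4-dien-2-yl]-2,2-dimethylcyclopentan-1-ol (carbinol configuration open) | OC1(C(=C)C/C=C(C)\CCl)C[C@H](O[Si](C)(C)C(C)(C)C)[C@@H](Br)C1(C)C
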